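**Retrosynthesis**
1. The curcuminoid comes from an unsymmetrical boron-templated condensation of feruloylacetone with the aryl-ether aldehyde.
2. The aryl ether C–O bond comes from a Pd-catalysed allylic etherification of vanillin. It retains configuration, so the cis-1,4-dioxygenated cyclohexene is set by enzymatic desymmetrisation of a meso diol.
3. **Key step:** the CH2–C(=O) bond of the side chain forms by radical hydroacylation of an isopropenyl group with the senecioyl (3-methylbut-2-enoyl) radical. The C-7 methyl stereocentre is set by the H-atom-transfer step.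
4. The carbocycle is taken pre-formed from the diol, so no ring-forming step is needed. The isopropenyl group is added trans by cuprate addition, the methyl and alkene by α′-methylation and dehydrogenation, and the axial alcohol by CBS reduction. Both benzene rings come from catechol via vanillin.

Assumption: the lipase delivers the (1S,4R) monoacetate. The enantiomer is available by hydrolysing the diacetate instead, and I assume a CBS catalyst enantiomer matched to the substrate can be found by screening.

---

**Step 1**
Reactants: 1 catechol
Product: 2 guaiacol (2-methoxyphenol)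
Conditions: DMC (3 equiv), K2CO3 (cat.), 160 °C, sealed vessel
Reagents that add atoms: dimethyl carbonate, COC(=O)OC
Why: Selective mono-O-methylation of catechol with dimethyl carbonate (BAl2 methylation of the phenoxide) stops at the mono-ether.

**Step 2**
Reactants: 2 guaiacol, 3 glyoxylic acid
Product: 4 4-hydroxy-3-methoxymandelic acid (racemic)
Conditions: aq. NaOH, 30 °C, 24 h; then H3O+
Reagents that add atoms: none
Why: Base-mediated hydroxyalkylation of the phenoxide with glyoxylic acid occurs para to the phenolate oxygen.

**Step 3**
Reactants: 4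
Product: 5 vanillin
Conditions: CuSO4 (cat.), aq. NaOH, O2 (air), 85 °C; then HCl
Reagents that add atoms: none
Why: Cu(II)-mediated oxidative decarboxylation of the benzylic α-hydroxy acid gives the aldehyde (industrial vanillin route).

**Step 4**
Reactants: 5 vanillin, 6 acetylacetone (5 equiv)
Product: 7 feruloylacetone
Conditions: B2O3, B(OBu)3, n-BuNH2 (cat.), EtOAc, 50 °C; then 1 M HCl, 60 °C
Reagents that add atoms: none
Why: A boron-templated Knoevenagel condensation at one methyl of the acetylacetone–boron chelate gives mono-condensation when acetylacetone is in excess (Pabon-type).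

**Step 5**
Reactants: 8 cis-cyclohex-2-ene-1,4-diol (meso)
Product: 9 (1S,4R)-4-hydroxycyclohex-2-en-1-yl acetate
Conditions: Amano lipase PS, vinyl acetate (1.5 equiv), t-BuOMe, 25 °C
Reagents that add atoms: vinyl acetate, C=COC(C)=O
Why: Lipase-catalysed desymmetrisation acylates one enantiotopic hydroxyl and sets the first stereocentre (the acetate carbon, which becomes C-1 of the target ring).

**Step 6**
Reactants: 9
Product: 10 (S)-4-oxocyclohex-2-en-1-yl acetate
Conditions: Dess–Martin periodinane, NaHCO3, CH2Cl2, 0 °C → rt
Reagents that add atoms: none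
Why: Mild oxidation of the free allylic alcohol to the γ-acetoxy enone leaves the acetate-bearing stereocentre untouched.

**Step 7**
Reactants: 10
Product: 11 (1S,2R)-4-oxo-2-(prop-1-en-2-yl)cyclohexyl acetate
Conditions: isopropenylMgBr, CuBr·SMe2, TMSCl, THF, −78 °C; then 1 M HCl
Reagents that add atoms: isopropenylmagnesium bromide, C=C(C)[Mg]Br
Why: Cuprate 1,4-addition occurs anti to the γ-acetoxy group and sets the isopropenyl-bearing stereocentre trans to the acetate.

**Step 8**
Reactants: 11
Product: 12 (1S,2R)-5-methyl-4-oxo-2-(prop-1-en-2-yl)cyclohexyl acetate (C-5 epimer mixture)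
Conditions: LiHMDS, THF, −78 °C; then MeI, DMPU, −78 → −20 °C
Reagents that add atoms: iodomethane, CI
Why: Kinetic enolisation occurs at the α-CH2 remote from the branched carbon, so methylation goes there; the new centre is erased in step 9.

**Step 9**
Reactants: 12
Product: 13 (1S,6R)-3-methyl-4-oxo-6-(prop-1-en-2-yl)cyclohex-2-en-1-yl acetate
Conditions: IBX·MPO (1.3 equiv), DMSO, 50 °C
Reagents that add atoms: none
Why: IBX dehydrogenation (Nicolaou) proceeds through the more substituted enol and gives the trisubstituted enone, which places the ring alkene between C-2 and C-3 and makes the acetate allylic.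

**Step 10**
Reactants: 13
Product: 14 (1S,4S,6R)-4-hydroxy-3-methyl-6-(prop-1-en-2-yl)cyclohex-2-en-1-yl acetate
Conditions: (R)-Me-CBS (20 mol%), catecholborane (1.5 equiv), toluene, −78 °C; then MeOH
Reagents that add atoms: none
Why: A CBS 1,2-reduction under catalyst control delivers the axial alcohol, cis to the acetate and trans to the isopropenyl group, which fixes the C-4 hydroxyl stereocentre.

**Step 11 (key radical step)**
Reactants: 14, 15 prenal (3-methylbut-2-enal)
Product: 16 (1R,4S,6R)-4-hydroxy-3-methyl-6-[(2S)-6-methyl-4-oxohept-5-en-2-yl]cyclohex-2-en-1-yl acetate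
Conditions: prenal (6 equiv), TIPS-SH (30 mol%), t-BuON=NOt-Bu (20 mol%, added slowly), PhCF3, 60 °C, 18 h
Reagents that add atoms: none (prenal is the reactant; H is transferred from the thiol)
Why: Proposed new method: the t-BuO•/silanethiyl radical abstracts the aldehyde H to give the senecioyl acyl radical, which adds to the terminal CH2 of the isopropenyl group (selective over the hindered trisubstituted ring alkene) to give a tertiary radical; the bulky silanethiol then donates H to the less hindered face of that radical, setting the C-7 methyl stereocentre with moderate diastereoselectivity (C-7 epimer removed by HPLC), and the closest known reaction is Kharasch/Roberts thiol-catalysed radical-chain hydroacylation of alkenes, with the conjugated acyl radical resisting decarbonylation.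

**Step 12**
Reactants: 16, 5 vanillin
Product: 17 4-{[(1R,4S,6R)-4-hydroxy-3-methyl-6-[(2S)-6-methyl-4-oxohept-5-en-2-yl]cyclohex-2-en-1-yl]oxy}-3-methoxybenzaldehyde
Conditions: Pd(PPh3)4 (5 mol%), K2CO3, THF, 45 °C
Reagents that add atoms: none
Why: Tsuji–Trost allylic etherification proceeds by double inversion (net retention), so the aryl ether forms cis to the C-4 hydroxyl and trans to the side chain, with phenoxide attack at the less hindered secondary terminus of the π-allyl.

**Step 13**
Reactants: 7 feruloylacetone, 17
Product: 18 bisabolocurcumin ether (target)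
Conditions: B2O3, B(OBu)3, EtOAc, 60 °C; then 17, n-BuNH2 (cat.), 40 °C, 16 h; then 5% aq. AcOH–MeOH, 50 °C
Reagents that add atoms: none
Why: Boron-templated Knoevenagel condensation of the terminal methyl of 7 with aldehyde 17 builds the (E,E)-dienone–enol core (Pabon-type); all stereocentres are remote and untouched.

---

**Compound list**

| # | Name | SMILES | Role |
|---|---|---|---|
| 1 | catechol | Oc1ccccc1O | starting material |
| 2 | guaiacol | COc1ccccc1O | intermediate |
| 3 | glyoxylic acid | O=CC(=O)O | starting material |
| 4 | 4-hydroxy-3-methoxymandelic acid | COc1cc(C(O)C(=O)O)ccc1O | intermediate |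
| 5 | vanillin | COc1cc(C=O)ccc1O | intermediate |
| 6 | acetylacetone | CC(=O)CC(C)=O | starting material |
| 7 | feruloylacetone | COc1cc(/C=C/C(=O)CC(C)=O)ccc1O | intermediate |
| 8 | cis-cyclohex-2-ene-1,4-diol (meso) | O[C@H]1CC[C@@H](O)C=C1 | starting material |
| 9 | (1S,4R)-4-hydroxycyclohex-2-en-1-yl acetate | CC(=O)O[C@H]1CC[C@@H](O)C=C1 | intermediate |
| 10 | (S)-4-oxocyclohex-2-en-1-yl acetate | CC(=O)O[C@H]1CCC(=O)C=C1 | intermediate |
| 11 | (1S,2R)-4-oxo-2-(prop-1-en-2-yl)cyclohexyl acetate | CC(=O)O[C@H]1CCC(=O)C[C@@H]1C(C)=C | intermediate |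
| 12 | (1S,2R)-5-methyl-4-oxo-2-(prop-1-en-2-yl)cyclohexyl acetate (C-5 epimers) | CC(=O)O[C@H]1CC(C)C(=O)C[C@@H]1C(C)=C | intermediate |
| 13 | (1S,6R)-3-methyl-4-oxo-6-(prop-1-en-2-yl)cyclohex-2-en-1-yl acetate | CC(=O)O[C@H]1C=C(C)C(=O)C[C@@H]1C(C)=C | intermediate |
| 14 | (1S,4S,6R)-4-hydroxy-3-methyl-6-(prop-1-en-2-yl)cyclohex-2-en-1-yl acetate | CC(=O)O[C@H]1C=C(C)[C@@H](O)C[C@@H]1C(C)=C | intermediate |
| 15 | prenal (3-methylbut-2-enal) | CC(C)=CC=O | starting material |
| 16 | (1R,4S,6R)-4-hydroxy-3-methyl-6-[(2S)-6-methyl-4-oxohept-5-en-2-yl]cyclohex-2-en-1-yl acetate | CC(=O)O[C@H]1C=C(C)[C@@H](O)C[C@@H]1[C@@H](C)CC(=O)C=C(C)C | intermediate |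
| 17 | aryl-ether aldehyde (4-O-cyclohexenyl vanillin) | O=Cc1ccc(O[C@H]2C=C(C)[C@@H](O)C[C@@H]2[C@@H](C)CC(=O)C=C(C)C)c(OC)c1 | intermediate |
| 18 | bisabolocurcumin ether | COc1cc(/C=C/C(=O)/C=C(O)/C=C/c2ccc(O[C@H]3C=C(C)[C@@H](O)C[C@@H]3[C@@H](C)CC(=O)C=C(C)C)c(OC)c2)ccc1O | target |

**Total steps:** 13
**Longest linear sequence:** 9 (steps 5 → 13)

**Three steps most likely to fail**
1. **Step 11, hydroacylation.** Risks are low yield, poor C-7 diastereoselectivity, and thiyl-mediated epimerisation of the allylic α-oxy C–H centres. Fallback: ozonolyse the isopropenyl group of 14 to the methyl ketone, do a Horner–Wadsworth–Emmons reaction with triethyl phosphonoacetate, set C-7 by asymmetric CuH conjugate reduction (reagent-controlled), then convert the ester to the Weinreb amide and add isobutenylmagnesium bromide.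
2. **Step 12, Tsuji–Trost etherification.** The π-allyl can give elimination to a diene or attack at the tertiary terminus. Fallback: use a double-Mitsunobu SN2 sequence instead, inverting C-1 with p-nitrobenzoic acid and then inverting back with vanillin, with the 4-OH transiently silylated.
3. **Step 10, CBS reduction.** Selectivity for the axial alcohol could be poor. Fallback: do a Luche reduction to the equatorial alcohol and invert it by Mitsunobu (p-nitrobenzoate), or use a ketoreductase enzyme to give the axial alcohol.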